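**Retrosynthetic overview**
1. The (1E,3E)-diene is cut at C1'–C2' (Heck): (R)-2-ethenyl-2-methylchroman-6-ol plus an (E)-alkenyl iodide that already carries the bought trimethylcyclohexene ring.
2. The chromanol is cut through both of its rings at once: an intramolecular Dötz benzannulation of a chromium alkoxy(vinyl)carbene whose terminal alkyne is tethered through the carbene oxygen closes the benzene ring and the dihydropyran ring together and leaves the C6 phenol free.
3. The tethering alcohol, (R)-3-methylhept-1-en-6-yn-3-ol, comes from (R)-linalool in one flask (ozonolysis, then Ohira–Bestmann homologation); the stereocentre is bought and never touched.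
4. The alkenyl iodide comes from dihydro-β-ionone (methyl ketone → terminal alkyne → Zr-catalysed carboalumination/iodination).
5. Ring order: cyclohexene ring purchased; benzene and pyran rings formed simultaneously in step 3.

Assumption: commercial (R)-(−)-linalool is taken as enantiomerically pure; the ee of 23 equals that of the linalool used.

**Step 1**
Reactants: 1 (R)-linalool
Product: 5 (3R)-3-methylhept-1-en-6-yn-3-ol, via ozonide 2 (not isolated), via hydroxy aldehyde 3 (not isolated), via lactol 4 (not isolated)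
Conditions: O3, CH2Cl2, −78 °C (stopped at consumption of 1); Me2S, −78 °C → rt; solvent exchanged for MeOH (acetone and excess Me2S leave with the CH2Cl2); then dimethyl (1-diazo-2-oxopropyl)phosphonate, K2CO3, MeOH, 0 °C → rt
Reagents that add atoms: dimethyl (1-diazo-2-oxopropyl)phosphonate, COP(=O)(OC)C(=[N+]=[N-])C(C)=O
Why: The electron-rich trisubstituted alkene is ozonised far faster than the vinyl group, reduction of ozonide 2 frees aldehyde 3, which rests as lactol 4, and in basic methanol the lactol reopens so that the Seyferth–Gilbert homologation (Ohira–Bestmann variant) turns the aldehyde carbon into the terminal alkyne in the same flask, which spares isolation of the small, volatile lactol and leaves the tertiary carbinol stereocentre untouched.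

**Step 2**
Reactants: 6 hexacarbonylchromium Cr(CO)6; 7 tributyl(ethenyl)stannane
Product: 10 tetramethylammonium pentacarbonyl(1-oxidoprop-2-en-1-ylidene)chromate [Me4N][(CO)5Cr=C(O)CH=CH2], via vinyllithium 8 (not isolated), via lithium acylchromate 9 (not isolated)
Conditions: 7, n-BuLi, THF, −78 °C; then 6, Et2O, 0 °C → rt; then Me4NBr, H2O, 0 °C
Reagents that add atoms: tetramethylammonium bromide, C[N+](C)(C)C.[Br-]
Why: Fischer acylmetalate synthesis, in which vinyllithium from tin–lithium exchange adds to a CO ligand of Cr(CO)6 and the acylchromate is kept as its tetramethylammonium salt, the usual precursor of acyloxycarbene complexes.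

**Step 3**
Reactants: 10 tetramethylammonium acylchromate; 5 (3R)-3-methylhept-1-en-6-yn-3-ol
Product: 15 (2R)-2-ethenyl-2-methyl-3,4-dihydro-2H-chromen-6-ol, via pivaloyloxycarbene complex 11 (not isolated), via lithium alkoxide 12 (not isolated), via alkoxycarbene complex 13 (not isolated), via tricarbonylchromium arene complex 14 (not isolated)
Conditions: t-BuCOCl, CH2Cl2, −40 °C; then 12 (from 5, n-BuLi, THF, −78 °C), −78 → −20 °C; then THF (0.01 M), 45 °C; then air, MeCN, rt
Reagents that add atoms: none
Why: Proposed new method: O-acylation of 10 gives the strongly electrophilic pivaloyloxycarbene 11, whose carbene carbon should undergo addition–elimination with alkoxide 12 (the known alcoholysis of acyloxycarbene complexes, extended here from primary and secondary alcohols to a tertiary lithium alkoxide, with the pivaloyl group blocking attack at the acyl carbon), and warming 13 then starts the known intramolecular Dötz benzannulation of an alkyne tethered through the carbene oxygen (CO loss, alkyne insertion with the tether placing the internal alkyne carbon next to the carbene carbon, CO insertion to a dienylketene, 6π electrocyclisation, tautomerisation), which closes the benzene and dihydropyran rings in one operation and carries the linalool stereocentre through unchanged because no bond to it is made or broken.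

**Step 4**
Reactants: 16 dihydro-β-ionone, 4-(2,6,6-trimethylcyclohex-1-en-1-yl)butan-2-one
Product: 20 2-(but-3-yn-1-yl)-1,3,3-trimethylcyclohex-1-ene, via lithium enolate 17 (not isolated), via enol phosphate 18 (not isolated), via lithium acetylide 19 (not isolated)
Conditions: LiN(iPr)2, THF, −78 °C; ClP(O)(OEt)2, −78 °C → rt; LiN(iPr)2 (2.3 equiv), −78 °C → rt; H2O
Reagents that add atoms: none
Why: Negishi's methyl ketone to alkyne conversion relies on kinetic deprotonation at the methyl group, O-phosphorylation and base-induced elimination of the enol phosphate, and the tetrasubstituted ring alkene is inert to it.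

**Step 5**
Reactants: 20 2-(but-3-yn-1-yl)-1,3,3-trimethylcyclohex-1-ene
Product: 22 2-[(3E)-4-iodo-3-methylbut-3-en-1-yl]-1,3,3-trimethylcyclohex-1-ene, via alkenylalane 21 (not isolated)
Conditions: Me3Al, Cp2ZrCl2 (25 mol %), CH2Cl2, 0 °C → rt; then I2, THF, −30 → 0 °C
Reagents that add atoms: trimethylaluminium, C[Al](C)C; iodine, II
Why: Negishi Zr-catalysed carboalumination adds methyl and aluminium syn across the terminal alkyne with aluminium at the terminus, and iodinolysis with retention gives the (E)-trisubstituted alkenyl iodide that fixes the C3'=C4' geometry.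

**Step 6**
Reactants: 15 (2R)-2-ethenyl-2-methyl-3,4-dihydro-2H-chromen-6-ol; 22 (E)-alkenyl iodide
Product: 23 (2R)-2-methyl-2-[(1E,3E)-4-methyl-6-(2,6,6-trimethylcyclohex-1-en-1-yl)hexa-1,3-dien-1-yl]-3,4-dihydro-2H-chromen-6-ol
Conditions: Pd(OAc)2 (10 mol %), Bu4NCl, NaHCO3, DMF, 40 °C, Ar
Reagents that add atoms: none
Why: Mizoroki–Heck coupling under ligand-free Jeffery conditions, in which the alkenylpalladium adds to the terminal vinyl carbon (the quaternary C2 blocks the other regiochemistry) and the only possible syn β-hydride elimination gives the (1E,3E)-diene with retention of the iodide geometry and no change at the stereocentre.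

**Compound list**
1 | (R)-linalool, (3R)-3,7-dimethylocta-1,6-dien-3-ol | C=C[C@](C)(O)CCC=C(C)C | starting material
2 | 3,3-dimethyl-5-[(3R)-3-hydroxy-3-methylpent-4-en-1-yl]-1,2,4-trioxolane (ozonide) | C=C[C@](C)(O)CCC1OOC(C)(C)O1 | intermediate
3 | (4R)-4-hydroxy-4-methylhex-5-enal (open form of 4) | C=C[C@](C)(O)CCC=O | intermediate
4 | (5R)-5-ethenyl-5-methyloxolan-2-ol (lactol, both anomers) | C=C[C@@]1(C)CCC(O)O1 | intermediate
5 | (3R)-3-methylhept-1-en-6-yn-3-ol | C=C[C@](C)(O)CCC#C | intermediate
6 | hexacarbonylchromium Cr(CO)6 | O=C=[Cr](=C=O)(=C=O)(=C=O)(=C=O)=C=O | starting material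
7 | tributyl(ethenyl)stannane | C=C[Sn](CCCC)(CCCC)CCCC | starting material
8 | vinyllithium | [Li]C=C | intermediate
9 | lithium pentacarbonyl(1-oxidoprop-2-en-1-ylidene)chromate | [Li+].C=CC([O-])=[Cr](=C=O)(=C=O)(=C=O)(=C=O)=C=O | intermediate
10 | tetramethylammonium pentacarbonyl(1-oxidoprop-2-en-1-ylidene)chromate | C[N+](C)(C)C.C=CC([O-])=[Cr](=C=O)(=C=O)(=C=O)(=C=O)=C=O | intermediate
11 | pentacarbonyl[1-(2,2-dimethylpropanoyloxy)prop-2-en-1-ylidene]chromium | C=CC(OC(=O)C(C)(C)C)=[Cr](=C=O)(=C=O)(=C=O)(=C=O)=C=O | intermediate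
12 | lithium (3R)-3-methylhept-1-en-6-yn-3-olate | [Li+].C=C[C@](C)([O-])CCC#C | intermediate
13 | pentacarbonyl{1-[(3R)-3-methylhept-1-en-6-yn-3-yl]oxyprop-2-en-1-ylidene}chromium | C=C[C@](C)(OC(C=C)=[Cr](=C=O)(=C=O)(=C=O)(=C=O)=C=O)CCC#C | intermediate
14 | tricarbonyl[η6-(2R)-2-ethenyl-2-methyl-3,4-dihydro-2H-chromen-6-ol]chromium (arene and Cr(CO)3 part written side by side) | C=C[C@@]1(C)CCc2cc(O)ccc2O1.O=C=[Cr](=C=O)=C=O | intermediate
15 | (2R)-2-ethenyl-2-methyl-3,4-dihydro-2H-chromen-6-ol | C=C[C@@]1(C)CCc2cc(O)ccc2O1 | intermediate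
16 | dihydro-β-ionone, 4-(2,6,6-trimethylcyclohex-1-en-1-yl)butan-2-one | CC(=O)CCC1=C(C)CCCC1(C)C | starting material
17 | lithium 4-(2,6,6-trimethylcyclohex-1-en-1-yl)but-1-en-2-olate | [Li+].C=C([O-])CCC1=C(C)CCCC1(C)C | intermediate
18 | diethyl 4-(2,6,6-trimethylcyclohex-1-en-1-yl)but-1-en-2-yl phosphate | C=C(OP(=O)(OCC)OCC)CCC1=C(C)CCCC1(C)C | intermediate
19 | lithium 4-(2,6,6-trimethylcyclohex-1-en-1-yl)but-1-yn-1-ide | [Li]C#CCCC1=C(C)CCCC1(C)C | intermediate
20 | 2-(but-3-yn-1-yl)-1,3,3-trimethylcyclohex-1-ene | C#CCCC1=C(C)CCCC1(C)C | intermediate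
21 | dimethyl[(1E)-2-methyl-4-(2,6,6-trimethylcyclohex-1-en-1-yl)but-1-en-1-yl]alane | C[Al](C)/C=C(\C)CCC1=C(C)CCCC1(C)C | intermediate
22 | 2-[(3E)-4-iodo-3-methylbut-3-en-1-yl]-1,3,3-trimethylcyclohex-1-ene | I/C=C(\C)CCC1=C(C)CCCC1(C)C | intermediate
23 | (2R)-2-methyl-2-[(1E,3E)-4-methyl-6-(2,6,6-trimethylcyclohex-1-en-1-yl)hexa-1,3-dien-1-yl]-3,4-dihydro-2H-chromen-6-ol | CC1=C(CC/C(C)=C/C=C/[C@@]2(C)CCc3cc(O)ccc3O2)C(C)(C)CCC1 | target

**Total step count:** 6. **Longest linear sequence:** 3 steps (1 → 5 → 15 → 23).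

**Steps most likely to fail, with fallbacks**

Step 3 is the largest risk. A hindered tertiary alkoxide has to displace pivalate at the carbene carbon, and the tertiary allylic alkoxycarbene 13 may ionise (racemise or eliminate) before it cyclises. The fallback forms the tertiary C–O–carbene link intramolecularly and builds the two rings one after the other; it sets out from 5 and 6 and returns at 15. Photolysis of 6 in THF gives pentacarbonyl(tetrahydrofuran)chromium F1. With 5 and Et3N at rt, F1 cycloisomerises the alkynol (the tertiary hydroxyl adds to the metal-activated alkyne terminus) to the cyclic carbene complex pentacarbonyl[(6R)-6-ethenyl-6-methyloxan-2-ylidene]chromium F2. Aminomethylation of its acidic α-CH2 with dimethyl(methylidene)ammonium iodide and Et3N gives the Mannich base pentacarbonyl[(6R)-3-[(dimethylamino)methyl]-6-ethenyl-6-methyloxan-2-ylidene]chromium F3. F3 loses dimethylamine on silica gel to the α-methylene carbene complex pentacarbonyl[(6R)-6-ethenyl-6-methyl-3-methylideneoxan-2-ylidene]chromium F4. Dötz benzannulation of F4 with acetylene (1 atm, THF, 50 °C) gives 14, and air oxidation gives 15.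

Step 6 is the second risk. The alkylpalladium intermediate has the aryloxy oxygen in the β-position (ring opening by β-aryloxy elimination), zerovalent palladium can ionise the tertiary allylic aryl ether, and the free electron-rich phenol is oxidation-sensitive. The fallback replaces the Heck reaction by metathesis and Suzuki coupling; it sets out from 15 and returns at 23. Cross-metathesis of the vinyl group with ethenylboronic acid pinacol ester (second-generation Hoveyda–Grubbs catalyst, CH2Cl2, 40 °C) gives the (E)-alkenylboronate (2R)-2-methyl-2-[(E)-2-(4,4,5,5-tetramethyl-1,3,2-dioxaborolan-2-yl)ethenyl]-3,4-dihydro-2H-chromen-6-ol F5. Suzuki–Miyaura coupling of F5 with 22 (Pd(dppf)Cl2, K3PO4, THF/H2O, rt) gives 23 with both alkene geometries fixed beforehand.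

Step 2 is the third risk. The parent vinyl acylchromate and the vinylcarbene complexes made from it are prone to polymerisation and conjugate addition. The fallback uses the stable trans-β-silylvinyl unit as a masked vinyl group; it sets out from 6 and returns at 15. (E)-(2-Bromoethenyl)trimethylsilane and t-BuLi (Et2O, −78 °C) give (E)-2-(trimethylsilyl)ethenyllithium F6, which adds to 6 to give the lithium acylchromate F7. Exchange with Me4NBr gives tetramethylammonium pentacarbonyl[(2E)-1-oxido-3-(trimethylsilyl)prop-2-en-1-ylidene]chromate F8. Under the conditions of step 3, F8 and t-BuCOCl give the pivaloyloxycarbene complex F9, and alkoxide 12 converts it into the alkoxycarbene complex F10. On warming, F10 undergoes the same benzannulation; the silyl group is expected to shift from C7 to oxygen at the cyclohexadienone stage, giving the arene complex F11 and, after air, the aryl silyl ether trimethyl{[(2R)-2-ethenyl-2-methyl-3,4-dihydro-2H-chromen-6-yl]oxy}silane F12. K2CO3 in MeOH cleaves F12 to 15.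

**Further compounds**
F1 | step 3 | pentacarbonyl(tetrahydrofuran)chromium Cr(CO)5(THF) | C1CC[O+](C1)[Cr-](=C=O)(=C=O)(=C=O)(=C=O)=C=O
F2 | step 3 | pentacarbonyl[(6R)-6-ethenyl-6-methyloxan-2-ylidene]chromium | C=C[C@@]1(C)CCCC(=[Cr](=C=O)(=C=O)(=C=O)(=C=O)=C=O)O1
F3 | step 3 | pentacarbonyl[(6R)-3-[(dimethylamino)methyl]-6-ethenyl-6-methyloxan-2-ylidene]chromium (C3 epimers) | C=C[C@@]1(C)CCC(CN(C)C)C(=[Cr](=C=O)(=C=O)(=C=O)(=C=O)=C=O)O1
F4 | step 3 | pentacarbonyl[(6R)-6-ethenyl-6-methyl-3-methylideneoxan-2-ylidene]chromium | C=C[C@@]1(C)CCC(=C)C(=[Cr](=C=O)(=C=O)(=C=O)(=C=O)=C=O)O1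
F5 | step 6 | (2R)-2-methyl-2-[(E)-2-(4,4,5,5-tetramethyl-1,3,2-dioxaborolan-2-yl)ethenyl]-3,4-dihydro-2H-chromen-6-ol | CC1(C)OB(/C=C/[C@@]2(C)CCc3cc(O)ccc3O2)OC1(C)C
F6 | step 2 | (E)-2-(trimethylsilyl)ethenyllithium | [Li]/C=C/[Si](C)(C)C
F7 | step 2 | lithium pentacarbonyl[(2E)-1-oxido-3-(trimethylsilyl)prop-2-en-1-ylidene]chromate | [Li+].C[Si](C)(C)/C=C/C([O-])=[Cr](=C=O)(=C=O)(=C=O)(=C=O)=C=O
F8 | step 2 | tetramethylammonium pentacarbonyl[(2E)-1-oxido-3-(trimethylsilyl)prop-2-en-1-ylidene]chromate | C[N+](C)(C)C.C[Si](C)(C)/C=C/C([O-])=[Cr](=C=O)(=C=O)(=C=O)(=C=O)=C=O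
F9 | step 2 | pentacarbonyl[(2E)-1-(2,2-dimethylpropanoyloxy)-3-(trimethylsilyl)prop-2-en-1-ylidene]chromium | C[Si](C)(C)/C=C/C(OC(=O)C(C)(C)C)=[Cr](=C=O)(=C=O)(=C=O)(=C=O)=C=O
F10 | step 2 | pentacarbonyl{(2E)-1-[(3R)-3-methylhept-1-en-6-yn-3-yl]oxy-3-(trimethylsilyl)prop-2-en-1-ylidene}chromium | C=C[C@](C)(OC(/C=C/[Si](C)(C)C)=[Cr](=C=O)(=C=O)(=C=O)(=C=O)=C=O)CCC#C
F11 | step 2 | tricarbonyl[η6-trimethyl{[(2R)-2-ethenyl-2-methyl-3,4-dihydro-2H-chromen-6-yl]oxy}silane]chromium (arene and Cr(CO)3 part written side by side) | C=C[C@@]1(C)CCc2cc(O[Si](C)(C)C)ccc2O1.O=C=[Cr](=C=O)=C=O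
F12 | step 2 | trimethyl{[(2R)-2-ethenyl-2-methyl-3,4-dihydro-2H-chromen-6-yl]oxy}silane | C=C[C@@]1(C)CCc2cc(O[Si](C)(C)C)ccc2O1
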